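## Retrosynthetic overview

1. Rings: A = acetoxycyclohexene, B = butenolide (O1, C2=O, C3, C4, C5; exocyclic carbon C6), C = epoxycyclohexane. The last bond made is C3–Ca (Ca = the alkenyl CH on C3); it divides pyrrhoxanthin into an (E)-alkenyl pinacol boronate carrying ring C and a linear C28 tetraene-triynoic acid carrying ring A.
2. Enabling feature: ring B with its exocyclic C5=C6 bond is a cyclised penta-2,4-diynoic acid (C3≡C4 and C5≡C6). The C2 carboxyl polarises C3≡C4 (hydride to C4, palladium to C3, so the ynoate α-carbon is joined to a nucleophilic alkenylboron carbon), supplies the O–H that makes the palladium hydride, and then closes O1–C5; one operation forms C3–Ca, ring B and the Z C5=C6 bond.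
3. Triynoic acid: Cadiot–Chodkiewicz coupling of 3-bromopropiolic acid onto a tetraene-diyne, which comes from a Horner–Wadsworth–Emmons union of a ring-A C15 phosphonate (Sonogashira of an enol triflate) with a C8 dienynal.
4. Boronate: the same enol triflate → methoxycarbonylation → reduction → Sharpless epoxidation (oxirane anti to the ring C–O bond) → aldehyde → boron–Wittig olefination.
5. Ring order: the carbocycles of rings A and C both come from (4R,6R)-actinol; the oxirane of ring C is closed in step 5; ring B is formed last, in the key step.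

Key step: step 19

Remark: (4R,6R)-actinol and (2E)-3-methylpent-2-en-4-yn-1-ol are taken as purchasable in enantiopure and geometrically pure form; the locants O1–C6 and Ca are those defined in the overview.

## Route

Step 1
Reactants: 1 (4R,6R)-4-hydroxy-2,2,6-trimethylcyclohexan-1-one (actinol); 2 tert-butyldimethylsilyl chloride
Product: 3 (4R,6R)-4-[(tert-butyldimethylsilyl)oxy]-2,2,6-trimethylcyclohexan-1-one
Conditions: TBSCl, imidazole, DMF, 25 °C
Reagents that add atoms: tert-butyldimethylsilyl chloride, CC(C)(C)[Si](C)(C)Cl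
Why: Standard silylation of the secondary alcohol; the ketone and both stereocentres are untouched.

Step 2
Reactants: 3 silyl-protected actinol; 4 N-phenylbis(trifluoromethanesulfonimide)
Product: 6 (4R)-4-[(tert-butyldimethylsilyl)oxy]-2,6,6-trimethylcyclohex-1-en-1-yl trifluoromethanesulfonate, via lithium enolate 5 (not isolated)
Conditions: LiN(iPr)2, THF, −78 → 0 °C; then PhNTf2, 0 → 25 °C
Reagents that add atoms: N-phenylbis(trifluoromethanesulfonimide), O=S(=O)(N(c1ccccc1)S(=O)(=O)C(F)(F)F)C(F)(F)F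
Why: The ketone has a single enolisable α-position, so enolate O-triflation should give one tetrasubstituted enol triflate; the methyl-bearing stereocentre is erased on purpose and the silyloxy stereocentre is not affected.

Step 3
Reactants: 6 enol triflate; 7 carbon monoxide; 8 methanol
Product: 9 methyl (4R)-4-[(tert-butyldimethylsilyl)oxy]-2,6,6-trimethylcyclohex-1-ene-1-carboxylate
Conditions: Pd(OAc)2 (5 mol %), PPh3 (10 mol %), Et3N, CO (1 atm), MeOH/DMF, 60 °C
Reagents that add atoms: carbon monoxide, [C-]#[O+]; methanol, CO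
Why: Palladium-catalysed alkoxycarbonylation of an enol triflate (oxidative addition, CO insertion, methanolysis) installs the one-carbon substituent of ring C.

Step 4
Reactants: 9 methyl ester
Product: 10 [(4R)-4-[(tert-butyldimethylsilyl)oxy]-2,6,6-trimethylcyclohex-1-en-1-yl]methanol
Conditions: iBu2AlH (2.5 equiv), CH2Cl2, −78 → 0 °C
Reagents that add atoms: none
Why: 1,2-Reduction of the hindered enoate by the aluminium hydride gives the allylic alcohol needed for directed epoxidation; the silyl ether is stable.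

Step 5
Reactants: 10 allylic alcohol; 11 tert-butyl hydroperoxide
Product: 12 [(1R,4S,6R)-4-[(tert-butyldimethylsilyl)oxy]-2,2,6-trimethyl-7-oxabicyclo[4.1.0]heptan-1-yl]methanol (oxirane anti to the silyloxy group)
Conditions: Ti(OiPr)4 (20 mol %), D-(−)-diethyl tartrate (24 mol %), tBuOOH, 4 Å MS, CH2Cl2, −20 °C
Reagents that add atoms: tert-butyl hydroperoxide, CC(C)(C)OO
Why: Sharpless asymmetric epoxidation of the tetrasubstituted allylic alcohol; the D-(−)-tartrate titanium complex should deliver oxygen to the face anti to the silyloxy group (also the less hindered face), setting both oxirane stereocentres.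

Step 6
Reactants: 12 epoxy alcohol
Product: 13 (1S,4S,6R)-4-[(tert-butyldimethylsilyl)oxy]-2,2,6-trimethyl-7-oxabicyclo[4.1.0]heptane-1-carbaldehyde
Conditions: (nPr4N)RuO4 (5 mol %), N-methylmorpholine N-oxide, 4 Å MS, CH2Cl2, 25 °C
Reagents that add atoms: none
Why: Ley–Griffith oxidation of the primary alcohol under neutral conditions; the aldehyde has no α-hydrogen, so the quaternary oxirane carbon cannot epimerise.

Step 7
Reactants: 13 epoxy aldehyde; 14 bis[(pinacolato)boryl]methane
Product: 15 2-[(E)-2-[(1S,4S,6R)-4-[(tert-butyldimethylsilyl)oxy]-2,2,6-trimethyl-7-oxabicyclo[4.1.0]heptan-1-yl]ethenyl]-4,4,5,5-tetramethyl-1,3,2-dioxaborolane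
Conditions: CH2(Bpin)2, lithium 2,2,6,6-tetramethylpiperidide, THF, 0 °C; then 13, −78 → 25 °C
Reagents that add atoms: bis[(pinacolato)boryl]methane, CC1(C)OB(CB2OC(C)(C)C(C)(C)O2)OC1(C)C
Why: Boron–Wittig olefination: the lithiated geminal bis(boronate) adds to the aldehyde and syn-elimination of B–O should give the (E)-alkenyl boronate, the bulky quaternary substituent enforcing the trans geometry.

Step 8
Reactants: 15 silyl-protected alkenyl boronate
Product: 16 (1R,3S,6S)-1,5,5-trimethyl-6-[(E)-2-(4,4,5,5-tetramethyl-1,3,2-dioxaborolan-2-yl)ethenyl]-7-oxabicyclo[4.1.0]heptan-3-ol, i.e. the free-hydroxy alkenyl boronate (same configuration as 15)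
Conditions: Bu4NF, AcOH (1:1), THF, 0 → 25 °C
Reagents that add atoms: none
Why: Acetic-acid-buffered fluoride desilylation removes the silyl ether in a near-neutral medium that should spare the pinacol boronate and the acid-sensitive vinyl oxirane.

Step 9
Reactants: 17 (2E)-3-methylpent-2-en-4-yn-1-ol; 18 phosphorus tribromide
Product: 19 (3E)-5-bromo-3-methylpent-3-en-1-yne
Conditions: PBr3 (0.4 equiv), pyridine (cat.), Et2O, −10 °C
Reagents that add atoms: phosphorus tribromide, BrP(Br)Br
Why: SN2 bromination of the primary allylic alcohol at low temperature keeps the E geometry and leaves the alkyne untouched.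

Step 10
Reactants: 19 allylic bromide; 20 triethyl phosphite
Product: 21 diethyl [(2E)-3-methylpent-2-en-4-yn-1-yl]phosphonate
Conditions: P(OEt)3 (neat), 90 °C
Reagents that add atoms: triethyl phosphite, CCOP(OCC)OCC
Why: Michaelis–Arbuzov reaction at the unhindered primary allylic bromide.

Step 11
Reactants: 6 enol triflate; 21 enynyl phosphonate
Product: 22 diethyl [(2E)-5-[(4R)-4-[(tert-butyldimethylsilyl)oxy]-2,6,6-trimethylcyclohex-1-en-1-yl]-3-methylpent-2-en-4-yn-1-yl]phosphonate
Conditions: Pd(PPh3)4 (5 mol %), CuI (10 mol %), iPr2NH, DMF, 50 °C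
Reagents that add atoms: none
Why: Sonogashira coupling of the terminal alkyne with the enol triflate makes the ring A–alkyne bond; the phosphonate and silyl ether are inert to the amine base.

Step 12
Reactants: 22 silyl-protected C15 phosphonate
Product: 23 diethyl [(2E)-5-[(4R)-4-hydroxy-2,6,6-trimethylcyclohex-1-en-1-yl]-3-methylpent-2-en-4-yn-1-yl]phosphonate
Conditions: Bu4NF, THF, 25 °C
Reagents that add atoms: none
Why: Fluoride desilylation; nothing else in the molecule is fluoride-labile.

Step 13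
Reactants: 23 hydroxy phosphonate; 24 acetic anhydride
Product: 25 (1R)-4-[(3E)-5-(diethoxyphosphoryl)-3-methylpent-3-en-1-yn-1-yl]-3,5,5-trimethylcyclohex-3-en-1-yl acetate
Conditions: Ac2O, pyridine, DMAP (cat.), CH2Cl2, 25 °C
Reagents that add atoms: acetic anhydride, CC(=O)OC(C)=O
Why: O-Acetylation installs the acetate of ring A with retention, because the C–O bond of the stereocentre is not broken.

Step 14
Reactants: 17 (2E)-3-methylpent-2-en-4-yn-1-ol
Product: 26 (2E)-3-methylpent-2-en-4-ynal
Conditions: MnO2, CH2Cl2, 25 °C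
Reagents that add atoms: none
Why: Chemoselective allylic oxidation; the volatile enynal is carried on as a solution.

Step 15
Reactants: 26 enynal; 27 (triphenylphosphoranylidene)acetaldehyde
Product: 28 (2E,4E)-5-methylhepta-2,4-dien-6-ynal
Conditions: Ph3P=CHCHO, toluene, 70 °C
Reagents that add atoms: (triphenylphosphoranylidene)acetaldehyde, O=CC=P(c1ccccc1)(c1ccccc1)c1ccccc1
Why: Wittig two-carbon homologation with a stabilised ylide is E-selective, and the more conjugated product reacts more slowly than 26.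

Step 16
Reactants: 25 acetoxy C15 phosphonate; 28 dienynal
Product: 30 (1R)-4-[(3E,5E,7E,9E)-3,10-dimethyldodeca-3,5,7,9-tetraene-1,11-diyn-1-yl]-3,5,5-trimethylcyclohex-3-en-1-yl acetate, via sodium phosphonate carbanion 29 (not isolated)
Conditions: NaN(SiMe3)2 (1.0 equiv), THF, −78 °C; then 28, −78 → 0 °C
Reagents that add atoms: none
Why: Horner–Wadsworth–Emmons olefination of the allylic phosphonate anion with the enal should give the new disubstituted double bond E; at −78 °C with one equivalent of base the acetate should survive.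

Step 17
Reactants: 31 propiolic acid; 32 bromine
Product: 33 3-bromoprop-2-ynoic acid
Conditions: KOH, Br2, H2O, 0 °C; acidic work-up (HCl)
Reagents that add atoms: bromine, BrBr
Why: Hypobromite bromination of the acidic acetylenic C–H of the carboxylate.

Step 18
Reactants: 30 tetraene-diyne acetate; 33 3-bromopropiolic acid
Product: 34 (6E,8E,10E,12E)-15-[(4R)-4-acetoxy-2,6,6-trimethylcyclohex-1-en-1-yl]-6,13-dimethylpentadeca-6,8,10,12-tetraene-2,4,14-triynoic acid
Conditions: CuCl (10 mol %), NH2OH·HCl, nBuNH2, THF/H2O, 0 °C; cold aqueous citric acid work-up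
Reagents that add atoms: none
Why: Cadiot–Chodkiewicz coupling of the terminal alkyne (as its copper acetylide) with the bromoalkyne; the carboxylate form of 33 and 34 should resist amine conjugate addition, and the low temperature should limit acetate aminolysis and decarboxylation (34 is used at once).

Step 19
Reactants: 34 triynoic acid; 16 alkenyl pinacol boronate
Product: 36 pyrrhoxanthin, via enynoic acid 35 (not isolated)
Conditions: Pd(PPh3)4 (5 mol %), H2O (3 equiv), 1,4-dioxane, 40 °C, dark; then Ag2CO3 (10 mol %), 25 °C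
Reagents that add atoms: none
Why: Proposed new method: zerovalent palladium is oxidised by the carboxylic acid O–H of 34 to a divalent palladium hydride carboxylate, which adds syn across the carboxyl-polarised C3≡C4 triple bond (H to C4, Pd to C3, the reverse of conjugate-addition regiochemistry); carboxylate-assisted, base-free transmetalation of the alkenyl group of 16 and reductive elimination then form the C3–Ca bond with retention of the E geometry, giving 35 with the C2 carboxyl cis to the C5≡C6 alkyne. The closest known reaction types are the Pd(PPh3)4/carboxylic-acid-catalysed syn-hydroarylation of alkynoates with organoboronic acids (organic group delivered to the ester-bearing carbon), the base-free transmetalation of alkenyl pinacol boronates to palladium carboxylates in oxidative Heck reactions, and the metal-catalysed lactonisation of (2Z)-2-en-4-ynoic acids to (Z)-γ-ylidenebutenolides. Ring B is closed by 5-exo-dig anti-addition of the carboxylate oxygen O1 to C5 of the metal-activated C5≡C6 triple bond (divalent palladium, completed by Ag2CO3), followed by protodemetalation. No stereocentre is formed: the syn hydropalladation fixes the C3=C4 geometry, the anti oxymetalation fixes the Z C5=C6 bond, and the four stereocentres and the E double bond of 16 are carried through unchanged. The step needs chemoselectivity for the ynoate triple bond over C5≡C6 and the ring-A alkyne, α-regioselectivity, and 5-exo over 6-endo closure; the first two should follow from the polarisation by the C2 carboxyl group and the steric shielding of the other alkynes, the last from the cis-carboxyl geometry and the known 5-exo preference of silver- and palladium-catalysed closures of such acids.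

## Compound list

1 | (4R,6R)-4-hydroxy-2,2,6-trimethylcyclohexan-1-one (actinol) | O[C@@H]1C[C@@H](C)C(=O)C(C)(C)C1 | starting material
2 | tert-butyldimethylsilyl chloride | CC(C)(C)[Si](C)(C)Cl | starting material
3 | (4R,6R)-4-[(tert-butyldimethylsilyl)oxy]-2,2,6-trimethylcyclohexan-1-one | CC(C)(C)[Si](C)(C)O[C@@H]1C[C@@H](C)C(=O)C(C)(C)C1 | intermediate
4 | N-phenylbis(trifluoromethanesulfonimide) | O=S(=O)(N(c1ccccc1)S(=O)(=O)C(F)(F)F)C(F)(F)F | starting material
5 | lithium (4R)-4-[(tert-butyldimethylsilyl)oxy]-2,6,6-trimethylcyclohex-1-en-1-olate | [Li+].[O-]C1=C(C)C[C@@H](O[Si](C)(C)C(C)(C)C)CC1(C)C | intermediate (not isolated)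
6 | (4R)-4-[(tert-butyldimethylsilyl)oxy]-2,6,6-trimethylcyclohex-1-en-1-yl trifluoromethanesulfonate | CC(C)(C)[Si](C)(C)O[C@@H]1CC(C)=C(OS(=O)(=O)C(F)(F)F)C(C)(C)C1 | intermediate
7 | carbon monoxide | [C-]#[O+] | starting material
8 | methanol | CO | starting material
9 | methyl (4R)-4-[(tert-butyldimethylsilyl)oxy]-2,6,6-trimethylcyclohex-1-ene-1-carboxylate | COC(=O)C1=C(C)C[C@@H](O[Si](C)(C)C(C)(C)C)CC1(C)C | intermediate
10 | [(4R)-4-[(tert-butyldimethylsilyl)oxy]-2,6,6-trimethylcyclohex-1-en-1-yl]methanol | OCC1=C(C)C[C@@H](O[Si](C)(C)C(C)(C)C)CC1(C)C | intermediate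
11 | tert-butyl hydroperoxide | CC(C)(C)OO | starting material
12 | [(1R,4S,6R)-4-[(tert-butyldimethylsilyl)oxy]-2,2,6-trimethyl-7-oxabicyclo[4.1.0]heptan-1-yl]methanol | OC[C@@]12O[C@]1(C)C[C@@H](O[Si](C)(C)C(C)(C)C)CC2(C)C | intermediate
13 | (1S,4S,6R)-4-[(tert-butyldimethylsilyl)oxy]-2,2,6-trimethyl-7-oxabicyclo[4.1.0]heptane-1-carbaldehyde | O=C[C@@]12O[C@]1(C)C[C@@H](O[Si](C)(C)C(C)(C)C)CC2(C)C | intermediate
14 | bis[(pinacolato)boryl]methane | CC1(C)OB(CB2OC(C)(C)C(C)(C)O2)OC1(C)C | starting material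
15 | 2-[(E)-2-[(1S,4S,6R)-4-[(tert-butyldimethylsilyl)oxy]-2,2,6-trimethyl-7-oxabicyclo[4.1.0]heptan-1-yl]ethenyl]-4,4,5,5-tetramethyl-1,3,2-dioxaborolane | CC1(C)OB(/C=C/[C@@]23O[C@]2(C)C[C@@H](O[Si](C)(C)C(C)(C)C)CC3(C)C)OC1(C)C | intermediate
16 | (1R,3S,6S)-1,5,5-trimethyl-6-[(E)-2-(4,4,5,5-tetramethyl-1,3,2-dioxaborolan-2-yl)ethenyl]-7-oxabicyclo[4.1.0]heptan-3-ol | CC1(C)OB(/C=C/[C@@]23O[C@]2(C)C[C@@H](O)CC3(C)C)OC1(C)C | intermediate
17 | (2E)-3-methylpent-2-en-4-yn-1-ol | C#C/C(C)=C/CO | starting material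
18 | phosphorus tribromide | BrP(Br)Br | starting material
19 | (3E)-5-bromo-3-methylpent-3-en-1-yne | C#C/C(C)=C/CBr | intermediate
20 | triethyl phosphite | CCOP(OCC)OCC | starting material
21 | diethyl [(2E)-3-methylpent-2-en-4-yn-1-yl]phosphonate | C#C/C(C)=C/CP(=O)(OCC)OCC | intermediate
22 | diethyl [(2E)-5-[(4R)-4-[(tert-butyldimethylsilyl)oxy]-2,6,6-trimethylcyclohex-1-en-1-yl]-3-methylpent-2-en-4-yn-1-yl]phosphonate | CC(C)(C)[Si](C)(C)O[C@@H]1CC(C)=C(C#C/C(C)=C/CP(=O)(OCC)OCC)C(C)(C)C1 | intermediate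
23 | diethyl [(2E)-5-[(4R)-4-hydroxy-2,6,6-trimethylcyclohex-1-en-1-yl]-3-methylpent-2-en-4-yn-1-yl]phosphonate | O[C@@H]1CC(C)=C(C#C/C(C)=C/CP(=O)(OCC)OCC)C(C)(C)C1 | intermediate
24 | acetic anhydride | CC(=O)OC(C)=O | starting material
25 | (1R)-4-[(3E)-5-(diethoxyphosphoryl)-3-methylpent-3-en-1-yn-1-yl]-3,5,5-trimethylcyclohex-3-en-1-yl acetate | CC(=O)O[C@@H]1CC(C)=C(C#C/C(C)=C/CP(=O)(OCC)OCC)C(C)(C)C1 | intermediate
26 | (2E)-3-methylpent-2-en-4-ynal | C#C/C(C)=C/C=O | intermediate
27 | (triphenylphosphoranylidene)acetaldehyde | O=CC=P(c1ccccc1)(c1ccccc1)c1ccccc1 | starting material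
28 | (2E,4E)-5-methylhepta-2,4-dien-6-ynal | C#C/C(C)=C/C=C/C=O | intermediate
29 | sodium salt of the α-phosphonate carbanion of 25 | [Na+].CC(=O)O[C@@H]1CC(C)=C(C#C/C(C)=C/[CH-]P(=O)(OCC)OCC)C(C)(C)C1 | intermediate (not isolated)
30 | (1R)-4-[(3E,5E,7E,9E)-3,10-dimethyldodeca-3,5,7,9-tetraene-1,11-diyn-1-yl]-3,5,5-trimethylcyclohex-3-en-1-yl acetate | CC(=O)O[C@@H]1CC(C)=C(C#C/C(C)=C/C=C/C=C/C=C(C)/C#C)C(C)(C)C1 | intermediate
31 | propiolic acid | C#CC(=O)O | starting material
32 | bromine | BrBr | starting material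
33 | 3-bromoprop-2-ynoic acid | OC(=O)C#CBr | intermediate
34 | (6E,8E,10E,12E)-15-[(4R)-4-acetoxy-2,6,6-trimethylcyclohex-1-en-1-yl]-6,13-dimethylpentadeca-6,8,10,12-tetraene-2,4,14-triynoic acid | CC(=O)O[C@@H]1CC(C)=C(C#C/C(C)=C/C=C/C=C/C=C(C)/C#CC#CC(=O)O)C(C)(C)C1 | intermediate
35 | (2Z,6E,8E,10E,12E)-15-[(4R)-4-acetoxy-2,6,6-trimethylcyclohex-1-en-1-yl]-2-[(E)-2-[(1S,4S,6R)-4-hydroxy-2,2,6-trimethyl-7-oxabicyclo[4.1.0]heptan-1-yl]ethenyl]-6,13-dimethylpentadeca-2,6,8,10,12-pentaene-4,14-diynoic acid | CC(=O)O[C@@H]1CC(C)=C(C#C/C(C)=C/C=C/C=C/C=C(C)/C#C/C=C(/C=C/[C@@]23O[C@]2(C)C[C@@H](O)CC3(C)C)C(=O)O)C(C)(C)C1 | intermediate (not isolated)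
36 | pyrrhoxanthin, (1R)-4-[(3E,5E,7E,9E,11Z)-11-[4-[(E)-2-[(1S,4S,6R)-4-hydroxy-2,2,6-trimethyl-7-oxabicyclo[4.1.0]heptan-1-yl]ethenyl]-5-oxofuran-2(5H)-ylidene]-3,10-dimethylundeca-3,5,7,9-tetraen-1-yn-1-yl]-3,5,5-trimethylcyclohex-3-en-1-yl acetate | CC(=O)O[C@@H]1CC(C)=C(C#C/C(C)=C/C=C/C=C/C=C(C)/C=C2C=C(/C=C/[C@@]34O[C@]3(C)C[C@@H](O)CC4(C)C)C(=O)O/2)C(C)(C)C1 | target

## Step count and risks

Total step count: 19. Longest linear sequence: 9 steps (steps 1–8, then step 19).

Steps most likely to fail: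

1. Step 19 (the step that carries the "Proposed new method" label). What may go wrong: hydropalladation at C5≡C6 or at the ring-A alkyne, or with reversed regiochemistry; palladium-mediated protodecarboxylation of the diynoic acid; acid-induced rearrangement of the vinyl oxirane of 16; 6-endo closure to a pyranone. Fallback (known chemistry), setting out from 30 and 16 and coming back at 36: anti-addition of bromine 32 to propiolic acid 31 gives (2E)-2,3-dibromoprop-2-enoic acid F1. Tandem Sonogashira coupling/5-exo-dig lactonisation of 30 with F1 (Pd(PPh3)4, CuI, Et3N, MeCN, 25 °C; the β-bromide cis to the carboxyl is the reactive one) should give the bromobutenolide (1R)-4-[(3E,5E,7E,9E,11Z)-11-(4-bromo-5-oxofuran-2(5H)-ylidene)-3,10-dimethylundeca-3,5,7,9-tetraen-1-yn-1-yl]-3,5,5-trimethylcyclohex-3-en-1-yl acetate F2. Suzuki–Miyaura coupling of F2 with 16 (Pd(PPh3)4, K3PO4, THF/H2O, 25 °C) then forms the same C3–Ca bond and gives 36.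

2. Step 18. What may go wrong: oxidative homocoupling of the polyenyne, copper-mediated decarboxylation of the bromopropiolate or of the product, aminolysis of the acetate, and degradation of the polyene during isolation of a free acid. Fallback, setting out from 28 and coming back at 34; it moves the diyne-forming coupling to a small robust fragment and introduces the carboxyl last. Palladium/copper-catalysed coupling of 28 with (bromoethynyl)triisopropylsilane (PdCl2(PPh3)2, CuI, iPr2NH, THF, 25 °C) gives (2E,4E)-5-methyl-9-[tri(propan-2-yl)silyl]nona-2,4-dien-6,8-diynal F3. Horner–Wadsworth–Emmons olefination of F3 with 25 (NaN(SiMe3)2, THF, −78 °C) gives (1R)-4-[(3E,5E,7E,9E)-3,10-dimethyl-14-[tri(propan-2-yl)silyl]tetradeca-3,5,7,9-tetraene-1,11,13-triyn-1-yl]-3,5,5-trimethylcyclohex-3-en-1-yl acetate F4. Brief treatment with Bu4NF (THF, 0 °C) gives the terminal diyne (1R)-4-[(3E,5E,7E,9E)-3,10-dimethyltetradeca-3,5,7,9-tetraene-1,11,13-triyn-1-yl]-3,5,5-trimethylcyclohex-3-en-1-yl acetate F5. Silver-catalysed carboxylation of F5 (AgI, Cs2CO3, CO2 1 atm, DMF, 25 °C; cold dilute acid) gives 34.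

3. Step 16. What may go wrong: loss of E selectivity at the new double bond, E/Z scrambling of the neighbouring trisubstituted alkene through the delocalised phosphonate anion, and attack of base or carbanion on the acetate. Fallback, setting out from 21 and 28 (with 6) and coming back at 30; the olefination is moved to a small, acetate-free, symmetric product whose geometry can be corrected before ring A is attached. Horner–Wadsworth–Emmons reaction of 21 with 28 (NaN(SiMe3)2, THF, −78 °C) gives (3E,5E,7E,9E)-3,10-dimethyldodeca-3,5,7,9-tetraene-1,11-diyne F6, which is equilibrated with catalytic iodine and crystallised as the all-E isomer. Mono-Sonogashira coupling of excess F6 with 6 (Pd(PPh3)4, CuI, iPr2NH, DMF) gives tert-butyl{[(1R)-4-[(3E,5E,7E,9E)-3,10-dimethyldodeca-3,5,7,9-tetraene-1,11-diyn-1-yl]-3,5,5-trimethylcyclohex-3-en-1-yl]oxy}dimethylsilane F7. Bu4NF gives the alcohol (1R)-4-[(3E,5E,7E,9E)-3,10-dimethyldodeca-3,5,7,9-tetraene-1,11-diyn-1-yl]-3,5,5-trimethylcyclohex-3-en-1-ol F8, and acetylation of F8 with 24 (pyridine, DMAP) gives 30.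

## Further compounds

F1 | step 19 | (2E)-2,3-dibromoprop-2-enoic acid | OC(=O)/C(Br)=C\Br
F2 | step 19 | (1R)-4-[(3E,5E,7E,9E,11Z)-11-(4-bromo-5-oxofuran-2(5H)-ylidene)-3,10-dimethylundeca-3,5,7,9-tetraen-1-yn-1-yl]-3,5,5-trimethylcyclohex-3-en-1-yl acetate | CC(=O)O[C@@H]1CC(C)=C(C#C/C(C)=C/C=C/C=C/C=C(C)/C=C2C=C(Br)C(=O)O/2)C(C)(C)C1
F3 | step 18 | (2E,4E)-5-methyl-9-[tri(propan-2-yl)silyl]nona-2,4-dien-6,8-diynal | O=C/C=C/C=C(C)/C#CC#C[Si](C(C)C)(C(C)C)C(C)C
F4 | step 18 | (1R)-4-[(3E,5E,7E,9E)-3,10-dimethyl-14-[tri(propan-2-yl)silyl]tetradeca-3,5,7,9-tetraene-1,11,13-triyn-1-yl]-3,5,5-trimethylcyclohex-3-en-1-yl acetate | CC(=O)O[C@@H]1CC(C)=C(C#C/C(C)=C/C=C/C=C/C=C(C)/C#CC#C[Si](C(C)C)(C(C)C)C(C)C)C(C)(C)C1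
F5 | step 18 | (1R)-4-[(3E,5E,7E,9E)-3,10-dimethyltetradeca-3,5,7,9-tetraene-1,11,13-triyn-1-yl]-3,5,5-trimethylcyclohex-3-en-1-yl acetate | CC(=O)O[C@@H]1CC(C)=C(C#C/C(C)=C/C=C/C=C/C=C(C)/C#CC#C)C(C)(C)C1
F6 | step 16 | (3E,5E,7E,9E)-3,10-dimethyldodeca-3,5,7,9-tetraene-1,11-diyne | C#C/C(C)=C/C=C/C=C/C=C(C)/C#C
F7 | step 16 | tert-butyl{[(1R)-4-[(3E,5E,7E,9E)-3,10-dimethyldodeca-3,5,7,9-tetraene-1,11-diyn-1-yl]-3,5,5-trimethylcyclohex-3-en-1-yl]oxy}dimethylsilane | CC(C)(C)[Si](C)(C)O[C@@H]1CC(C)=C(C#C/C(C)=C/C=C/C=C/C=C(C)/C#C)C(C)(C)C1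
F8 | step 16 | (1R)-4-[(3E,5E,7E,9E)-3,10-dimethyldodeca-3,5,7,9-tetraene-1,11-diyn-1-yl]-3,5,5-trimethylcyclohex-3-en-1-ol | O[C@@H]1CC(C)=C(C#C/C(C)=C/C=C/C=C/C=C(C)/C#C)C(C)(C)C1
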